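**Plan**

- Retrosynthesis: remove the ten benzyl ethers and the two gallate esters (O3 and O5 acyl bonds), take the C3 carbinol back to a C3 ketone, the ketone back to a 3-nitro-2H-chromene, then cut C3–C4 (Henry) and O1–C2 (oxa-Michael).
- Enabling feature: C4 is a one-carbon substituent of ring A flanked by the two ortho oxygens O1 and O5, so it is the formyl carbon of a 2,6-dihydroxybenzaldehyde. C3 is an oxygenated carbon next to the O1-bearing benzylic C2, so it is the nitronate carbon of a β-nitrostyrene, with nitro standing in for the C3 oxygen.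
- Forward: ring A aldehyde and ring B nitrostyrene are joined and ring C is closed in one operation (O1–C2, then C3–C4). Nitroalkene to ketone, reduction, double galloylation and hydrogenolysis follow.
- Stereochemistry: C2 of the flavan-3-one is α to the carbonyl and labile, so one dynamic kinetic transfer hydrogenation sets C2 (R) and C3 (R) together; the 2,3-cis relation comes from hydride entering anti to the 2-aryl group.
- O5 versus O7: the para hydroxyl of the aldehyde is benzylated first, and the ortho hydroxyl not used in ring closure is left as the free 5-OH that takes the second gallate.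

Key step: step 3

Assumption: the Ru catalyst in step 5 is used as the enantiomer that reduces the (2R)-ketone at the Si face of C3.

**Route**

Step 1
Reactants: 1 2,4,6-trihydroxybenzaldehyde
Product: 2 4-(benzyloxy)-2,6-dihydroxybenzaldehyde
Conditions: BnBr (1.0 equiv), CsHCO3 (1.2 equiv), MeCN, 60 °C
Reagents that add atoms: benzyl bromide, BrCc1ccccc1
Why: The 4-OH is para to the formyl group, is the most acidic hydroxyl and is the only one not hydrogen-bonded to the carbonyl, so a bicarbonate base with one equivalent of halide should give the 4-O-benzyl ether selectively (regioselective Williamson etherification).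

Step 2
Reactants: 3 3,4,5-tris(benzyloxy)benzaldehyde; 4 nitromethane
Product: 5 (E)-1,2,3-tris(benzyloxy)-5-(2-nitroethenyl)benzene
Conditions: MeNO2 (5 equiv), NH4OAc, AcOH, 100 °C
Reagents that add atoms: none
Why: Henry condensation (nitroaldol addition, then dehydration) should give the conjugated (E)-nitrostyrene as the thermodynamic product.

Step 3
Reactants: 2 4-(benzyloxy)-2,6-dihydroxybenzaldehyde; 5 (E)-1,2,3-tris(benzyloxy)-5-(2-nitroethenyl)benzene
Product: 8 rac-7-(benzyloxy)-3-nitro-2-[3,4,5-tris(benzyloxy)phenyl]-2H-chromen-5-ol, via nitro aldehyde 6 (not isolated), via nitro alcohol 7 (not isolated)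
Conditions: DABCO (0.5 equiv), 4 Å MS, MeCN, 60 °C
Reagents that add atoms: none
Why: DABCO forms the phenoxide of 2, which adds to the β-carbon of nitroalkene 5 (oxa-Michael) to give the nitronate of 6; the nitronate carbon then attacks the neighbouring formyl group (intramolecular Henry reaction) and closes ring C by forming the C3–C4 bond in a 6-exo-trig mode (enolexo nitronate), and E1cB loss of water from 7 gives the conjugated nitrochromene and pulls the reversible steps forward. The closest known reaction type is the amine-mediated tandem oxa-Michael–Henry–dehydration of salicylaldehydes with β-nitrostyrenes to 2-aryl-3-nitro-2H-chromenes. The only stereocenter that survives is C2; it is formed racemic on purpose, because it becomes α to the C3 carbonyl in 10 and is set together with C3 in step 5. The step needs O-attack rather than C-attack by the electron-rich ring A and closure onto the formyl carbon: the two ortho hydroxyls of 2 are homotopic, so either gives the same product, the aldehyde is the only electrophile within reach of the nitronate, and the hydroxyl left over is the 5-OH that later carries a galloyl group while O7 is already a benzyl ether.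

Step 4
Reactants: 8 rac-7-(benzyloxy)-3-nitro-2-[3,4,5-tris(benzyloxy)phenyl]-2H-chromen-5-ol
Product: 10 rac-7-(benzyloxy)-5-hydroxy-2-[3,4,5-tris(benzyloxy)phenyl]chroman-3-one, via oxime 9 (not isolated)
Conditions: Fe powder (6 equiv), AcOH/THF/H2O, 60 °C, N2
Reagents that add atoms: water, O
Why: Dissolving-metal reduction of a conjugated nitroalkene in aqueous acetic acid (reductive Nef-type conversion, as in the classical nitrostyrene-to-arylacetone reaction) should reduce 8 to oxime 9, cleave its N–O bond and hydrolyse the C=N bond to the ketone, while benzyl ethers and the phenol are untouched; no stereocenter is set and C2 stays racemic and labile.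

Step 5
Reactants: 10 rac-7-(benzyloxy)-5-hydroxy-2-[3,4,5-tris(benzyloxy)phenyl]chroman-3-one
Product: 11 (2R,3R)-7-(benzyloxy)-2-[3,4,5-tris(benzyloxy)phenyl]chromane-3,5-diol
Conditions: RuCl(TsDPEN)(p-cymene) (2 mol %, the enantiomer that gives the (2R,3R) product), HCO2H/Et3N (1:1), EtOAc, 40 °C, Ar
Reagents that add atoms: none
Why: Noyori–Ikariya asymmetric transfer hydrogenation run as a dynamic kinetic resolution: C2 of 10 is α to the carbonyl, benzylic and O-substituted, so its enantiomers interconvert through the enol in the amine-buffered medium while the catalyst reduces the (2R)-ketone faster, hydride entering at C3 anti to the 2-aryl group, which sets C3 (R) and fixes C2 (R) as the 2,3-cis alcohol.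

Step 6
Reactants: 11 (2R,3R)-7-(benzyloxy)-2-[3,4,5-tris(benzyloxy)phenyl]chromane-3,5-diol; 12 3,4,5-tris(benzyloxy)benzoic acid (3 equiv)
Product: 13 (2R,3R)-7-(benzyloxy)-2-[3,4,5-tris(benzyloxy)phenyl]chromane-3,5-diyl bis[3,4,5-tris(benzyloxy)benzoate]
Conditions: DCC (3 equiv), DMAP (0.5 equiv), CH2Cl2, 0 °C to rt
Reagents that add atoms: none
Why: Steglich esterification through the acylpyridinium ion should acylate both the 5-phenol and the axial 3-OH with excess acid, and neither C2 nor C3 can epimerize under these conditions.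

Step 7
Reactants: 13 (2R,3R)-7-(benzyloxy)-2-[3,4,5-tris(benzyloxy)phenyl]chromane-3,5-diyl bis[3,4,5-tris(benzyloxy)benzoate]
Product: 14 epigallocatechin 3,5-digallate, (2R,3R)-7-hydroxy-2-(3,4,5-trihydroxyphenyl)chromane-3,5-diyl bis(3,4,5-trihydroxybenzoate)
Conditions: H2 (1 atm), Pd(OH)2/C, THF/MeOH, rt
Reagents that add atoms: none
Why: Catalytic hydrogenolysis should cleave all ten benzyl ethers under neutral conditions, while the two aryl esters and the cyclic benzylic C2–O1 bond are retained, as in the debenzylation of perbenzylated catechin gallates.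

**Compound list**

1 | 2,4,6-trihydroxybenzaldehyde | O=Cc1c(O)cc(O)cc1O | starting material
2 | 4-(benzyloxy)-2,6-dihydroxybenzaldehyde | O=Cc1c(O)cc(OCc2ccccc2)cc1O | intermediate
3 | 3,4,5-tris(benzyloxy)benzaldehyde | O=Cc1cc(OCc2ccccc2)c(OCc2ccccc2)c(OCc2ccccc2)c1 | starting material
4 | nitromethane | C[N+](=O)[O-] | starting material
5 | (E)-1,2,3-tris(benzyloxy)-5-(2-nitroethenyl)benzene | [O-][N+](=O)/C=C/c1cc(OCc2ccccc2)c(OCc2ccccc2)c(OCc2ccccc2)c1 | intermediate
6 | rac-4-(benzyloxy)-2-hydroxy-6-{2-nitro-1-[3,4,5-tris(benzyloxy)phenyl]ethoxy}benzaldehyde (oxa-Michael adduct, not isolated) | O=Cc1c(O)cc(OCc2ccccc2)cc1OC(C[N+](=O)[O-])c1cc(OCc2ccccc2)c(OCc2ccccc2)c(OCc2ccccc2)c1 | intermediate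
7 | 7-(benzyloxy)-3-nitro-2-[3,4,5-tris(benzyloxy)phenyl]chromane-4,5-diol (Henry adduct, racemic diastereomer mixture, not isolated) | Oc1cc(OCc2ccccc2)cc2c1C(O)C([N+](=O)[O-])C(c1cc(OCc3ccccc3)c(OCc3ccccc3)c(OCc3ccccc3)c1)O2 | intermediate
8 | rac-7-(benzyloxy)-3-nitro-2-[3,4,5-tris(benzyloxy)phenyl]-2H-chromen-5-ol | Oc1cc(OCc2ccccc2)cc2c1C=C([N+](=O)[O-])C(c1cc(OCc3ccccc3)c(OCc3ccccc3)c(OCc3ccccc3)c1)O2 | intermediate
9 | rac-7-(benzyloxy)-5-hydroxy-2-[3,4,5-tris(benzyloxy)phenyl]chroman-3-one oxime (not isolated) | Oc1cc(OCc2ccccc2)cc2c1CC(=NO)C(c1cc(OCc3ccccc3)c(OCc3ccccc3)c(OCc3ccccc3)c1)O2 | intermediate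
10 | rac-7-(benzyloxy)-5-hydroxy-2-[3,4,5-tris(benzyloxy)phenyl]chroman-3-one (C2 labile) | Oc1cc(OCc2ccccc2)cc2c1CC(=O)C(c1cc(OCc3ccccc3)c(OCc3ccccc3)c(OCc3ccccc3)c1)O2 | intermediate
11 | (2R,3R)-7-(benzyloxy)-2-[3,4,5-tris(benzyloxy)phenyl]chromane-3,5-diol (2,3-cis) | Oc1cc(OCc2ccccc2)cc2c1C[C@@H](O)[C@@H](c1cc(OCc3ccccc3)c(OCc3ccccc3)c(OCc3ccccc3)c1)O2 | intermediate
12 | 3,4,5-tris(benzyloxy)benzoic acid | OC(=O)c1cc(OCc2ccccc2)c(OCc2ccccc2)c(OCc2ccccc2)c1 | starting material
13 | (2R,3R)-7-(benzyloxy)-2-[3,4,5-tris(benzyloxy)phenyl]chromane-3,5-diyl bis[3,4,5-tris(benzyloxy)benzoate] | O=C(Oc1cc(OCc2ccccc2)cc2c1C[C@@H](OC(=O)c1cc(OCc3ccccc3)c(OCc3ccccc3)c(OCc3ccccc3)c1)[C@@H](c1cc(OCc3ccccc3)c(OCc3ccccc3)c(OCc3ccccc3)c1)O2)c1cc(OCc2ccccc2)c(OCc2ccccc2)c(OCc2ccccc2)c1 | intermediate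
14 | epigallocatechin 3,5-digallate, (2R,3R) | O=C(Oc1cc(O)cc2c1C[C@@H](OC(=O)c1cc(O)c(O)c(O)c1)[C@@H](c1cc(O)c(O)c(O)c1)O2)c1cc(O)c(O)c(O)c1 | target

**Count and risks**

Total step count: 7. Longest linear sequence: 6 steps (1 → 2 → 8 → 10 → 11 → 13 → 14); step 2 is a one-step side branch.

Steps most likely to fail:

Step 3. The second free ortho hydroxyl, as phenoxide or as a hydrogen-bond donor to the carbonyl, may deactivate the aldehyde so that the Henry closure is slower than reversal of the oxa-Michael addition, and C-alkylation of ring A may compete. The fallback sets out from 2 and returns at 8. Compound 2 is mono-protected with MOMCl (1.0 equiv) and i-Pr2NEt in CH2Cl2 at 0 °C to give 4-(benzyloxy)-2-hydroxy-6-(methoxymethoxy)benzaldehyde F1. F1 and 5 are then joined under iminium activation (pyrrolidine and PhCO2H, 30 mol % each, EtOH, 80 °C), where the nitronate closes ring C onto the iminium carbon and the amine is expelled, to give rac-7-(benzyloxy)-5-(methoxymethoxy)-3-nitro-2-[3,4,5-tris(benzyloxy)phenyl]-2H-chromene F2. Catalytic HCl in MeOH/THF at 40 °C removes the acetal and gives 8.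

Step 5. Epimerization at C2 may be slower than reduction, or the catalyst may discriminate poorly between the faces of a carbonyl flanked by two sp3 carbons, which would erode enantiomeric purity. The fallback sets out from 10 and returns at 11. Compound 10 is reduced with LiBH(s-Bu)3 (2.2 equiv, THF, −78 °C), a bulky hydride that attacks flavan-3-ones anti to the 2-aryl group, to the racemic 2,3-cis diol, that is 11 together with its enantiomer (2S,3S)-7-(benzyloxy)-2-[3,4,5-tris(benzyloxy)phenyl]chromane-3,5-diol F3. Preparative chromatography on a chiral stationary phase then separates 11 from F3.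

Step 4. Over-reduction at nitrogen, or air oxidation of the electron-rich enolizable ketone during the warm acidic reaction, may consume the product. The fallback sets out from 8 and returns at 10. The C3=C4 bond of 8 is reduced with NaBH4 (THF/MeOH, 0 °C) to rac-7-(benzyloxy)-3-nitro-2-[3,4,5-tris(benzyloxy)phenyl]chroman-5-ol F4 (mixture of C3 epimers). Its nitronate (NaOMe, MeOH) is added to aqueous TiCl3 buffered with NH4OAc at 0 °C (reductive Nef reaction), which gives 10.

**Further compounds**

F1 | step 3 | 4-(benzyloxy)-2-hydroxy-6-(methoxymethoxy)benzaldehyde | COCOc1cc(OCc2ccccc2)cc(O)c1C=O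
F2 | step 3 | rac-7-(benzyloxy)-5-(methoxymethoxy)-3-nitro-2-[3,4,5-tris(benzyloxy)phenyl]-2H-chromene | COCOc1cc(OCc2ccccc2)cc2c1C=C([N+](=O)[O-])C(c1cc(OCc3ccccc3)c(OCc3ccccc3)c(OCc3ccccc3)c1)O2
F3 | step 5 | (2S,3S)-7-(benzyloxy)-2-[3,4,5-tris(benzyloxy)phenyl]chromane-3,5-diol | Oc1cc(OCc2ccccc2)cc2c1C[C@H](O)[C@H](c1cc(OCc3ccccc3)c(OCc3ccccc3)c(OCc3ccccc3)c1)O2
F4 | step 4 | rac-7-(benzyloxy)-3-nitro-2-[3,4,5-tris(benzyloxy)phenyl]chroman-5-ol | Oc1cc(OCc2ccccc2)cc2c1CC([N+](=O)[O-])C(c1cc(OCc3ccccc3)c(OCc3ccccc3)c(OCc3ccccc3)c1)O2
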